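Retrosynthesis (locants of cyclohepta[b]furan-2-one: lactone O1–C2–C3, ring C3a, C4–C8, C8a; side chain C1'–C4'): remove the C8 angelate, the C2'=C3' unsaturation and an O4 silyl group, open the lactone C2–O1 bond, turn the C7 ketol into an exocyclic C7=C1' alkene, then cut C3a–C4 and C5–C6 together, which excises C4–C5 as one O-vinyl group.
Enabling feature: in the seven-membered ring, C4 is a carbinol next to C3a, which carries the 2-carboxyallyl carbon C3 (a homoallylic alcohol, the retron of an aldehyde allylboration); and O=C4–C5–C6–C7=C1' is a 4-pentenal (the retron of a Claisen rearrangement) once the C7 ketol is masked as an alkene.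
Forward: threitol acetonide (C8, C8a) → propynyl → alkenylstannane → enone → (S)-allylic vinyl ether on one arm; aldehyde → Morita–Baylis–Hillman carbonate → allylboronate on the other arm; one thermal domino then closes the carbocycle; the lactone ring is closed afterwards; ketol, angelate and enone are finished last.
Stereochemistry: C8 and C8a come from (−)-2,3-O-isopropylidene-D-threitol; C6 by chirality transfer from a CBS-set carbinol in the chair Claisen step; C3a and C4 from the closed allylboration transition state under 1,3-allylic strain; C7 by osmylation anti to the C8–O bond.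

Key step: step 14

Remark: compounds 1, 8, 11, 15 and 27 are taken as commercial; target locants are used for all intermediates.

Step 1
Reactants: 1 (4R,5R)-2,2-dimethyl-1,3-dioxolane-4,5-dimethanol
Product: 2 mono-TBS ether of 1
Conditions: NaH (1.0 equiv), THF, 0 °C; then TBSCl (1.0 equiv), 0 → 23 °C
Reagents that add atoms: tert-butyldimethylsilyl chloride, CC(C)(C)[Si](C)(C)Cl
Why: Monosilylation of the C2-symmetric diol through its monosodium alkoxide (O-silylation) should give the mono-TBS ether without touching either stereocentre.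

Step 2
Reactants: 2 mono-TBS ether
Product: 3 trans-dioxolane carbaldehyde
Conditions: Dess–Martin periodinane, NaHCO3, CH2Cl2, 0 → 23 °C
Reagents that add atoms: none
Why: Dess–Martin oxidation of the primary alcohol should give the α-alkoxy aldehyde under buffered conditions, and the trans-dioxolane is in any case the stable isomer.

Step 3
Reactants: 3 trans-dioxolane carbaldehyde
Product: 4 1,1-dibromoalkene
Conditions: CBr4, PPh3, Et3N, CH2Cl2, 0 °C
Reagents that add atoms: carbon tetrabromide, BrC(Br)(Br)Br
Why: Corey–Fuchs dibromo-olefination (Wittig-type reaction of Ph3P=CBr2 made in the flask) adds the carbon that becomes C6, the aldehyde carbon being the future C7.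

Step 4
Reactants: 4 1,1-dibromoalkene
Product: 6 propynyl dioxolane, via lithium acetylide 5 (not isolated)
Conditions: n-BuLi (2.2 equiv), THF, −78 °C; then MeI, DMPU, −78 → 23 °C
Reagents that add atoms: iodomethane, CI
Why: In the second stage of the Corey–Fuchs sequence, elimination and bromine–lithium exchange give acetylide 5, whose C-methylation installs the C6 methyl group.

Step 5
Reactants: 6 propynyl dioxolane
Product: 7 alkenylstannane (tin on the carbon bound to the dioxolane; methyl cis to the dioxolane)
Conditions: Bu3SnH, Mo(CO)3(CNt-Bu)3 (2 mol %), hydroquinone, THF, 55 °C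
Reagents that add atoms: tributyltin hydride, CCCC[SnH](CCCC)CCCC
Why: Molybdenum-catalysed syn-hydrostannation of a propargylic ether should place tin on the alkyne carbon next to the oxygenated carbon and hydrogen cis to it, which fixes the trisubstituted alkene geometry.

Step 6
Reactants: 7 alkenylstannane; 8 butanoyl chloride
Product: 9 α-branched (E)-enone
Conditions: PdCl2(MeCN)2 (5 mol %), 1,2-dichloroethane, 60 °C
Reagents that add atoms: none
Why: Stille acylation of the alkenylstannane with the acid chloride should proceed with retention of alkene geometry and attach the four-carbon side chain (C1'–C4') to C7.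

Step 7
Reactants: 9 enone
Product: 10 (S)-allylic alcohol
Conditions: (R)-2-methyl-CBS-oxazaborolidine (20 mol %), catecholborane, toluene, −78 °C; then MeOH, aq NaOH
Reagents that add atoms: none
Why: Corey–Bakshi–Shibata 1,2-reduction with the (R)-oxazaborolidine (alkenyl as the large group, propyl as the small one) should set the (S)-carbinol at C1' by reagent control; this centre later relays its chirality to C6.

Step 8
Reactants: 10 (S)-allylic alcohol; 11 butyl vinyl ether
Product: 12 allyl vinyl ether
Conditions: Pd(OCOCF3)2 (5 mol %), 4,7-diphenyl-1,10-phenanthroline (5 mol %), Et3N, neat 11, air, 40 °C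
Reagents that add atoms: none
Why: Palladium-catalysed transfer vinylation (transetherification) of the secondary alcohol installs the O-vinyl group that becomes C4–C5 and O4, with the carbinol configuration untouched.

Step 9
Reactants: 12 allyl vinyl ether
Product: 13 primary alcohol
Conditions: TBAF, THF, 0 °C
Reagents that add atoms: none
Why: Fluoride cleavage of the primary TBS ether leaves the vinyl ether and the acetonide intact.

Step 10
Reactants: 13 primary alcohol
Product: 14 aldehyde
Conditions: Dess–Martin periodinane, pyridine, CH2Cl2, 0 °C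
Reagents that add atoms: none
Why: Pyridine-buffered Dess–Martin oxidation should give the α-alkoxy aldehyde (future C3a) while sparing the acid-labile vinyl ether.

Step 11
Reactants: 14 aldehyde; 15 tert-butyl acrylate
Product: 16 Morita–Baylis–Hillman adduct (both carbinol epimers)
Conditions: DABCO (1 equiv), neat 15 (excess), 23 °C, 5–7 d
Reagents that add atoms: none
Why: The Morita–Baylis–Hillman reaction of the activated α-alkoxy aldehyde forms the C3a–C3 bond, and the new carbinol centre is irrelevant because it is removed in step 13.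

Step 12
Reactants: 16 Morita–Baylis–Hillman adduct
Product: 17 allylic tert-butyl carbonate
Conditions: Boc2O, DMAP (10 mol %), CH2Cl2, 0 → 23 °C
Reagents that add atoms: di-tert-butyl dicarbonate, CC(C)(C)OC(=O)OC(=O)OC(C)(C)C
Why: DMAP-catalysed O-acylation turns the allylic alcohol into a carbonate leaving group for the SN2' borylation.

Step 13
Reactants: 17 allylic carbonate
Product: 18 (E)-2-(tert-butoxycarbonyl)allyl boronate
Conditions: B2pin2, CuCl (5 mol %), Xantphos (5 mol %), KOt-Bu (10 mol %), THF, 23 °C
Reagents that add atoms: bis(pinacolato)diboron, CC1(C)OB(OC1(C)C)B1OC(C)(C)C(C)(C)O1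
Why: Copper-catalysed γ-selective (SN2') allylic borylation should give the allylboronate with the dioxolane trans to the ester and cis to CH2B, the usual outcome of SN2' substitution of Morita–Baylis–Hillman ester derivatives.

Step 14
Reactants: 18 allyl vinyl ether allylboronate
Product: 21 cycloheptane γ-hydroxy α-methylene ester, via Claisen aldehyde 19 (not isolated), via cyclic borate 20 (not isolated)
Conditions: toluene (0.005 M), BHT (cat.), base-washed sealed vessel, 120 °C; then aq NaHCO3, 23 °C
Reagents that add atoms: none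
Why: Proposed new method: on heating, the allyl vinyl ether of 18 should undergo a chair (3,3)-sigmatropic Claisen rearrangement (C5–C6 formed, C1'–O cleaved) that unmasks the C4 aldehyde 19, and this aldehyde should then be captured by the tethered 2-alkoxycarbonylallyl boronate through a closed six-membered chair transition state (C3a–C4 formed with allyl transposition, releasing the exo-methylene acrylate) to give borate 20, hydrolysed on work-up to 21; the closest known reaction types are the aliphatic Claisen rearrangement, the thermal addition of 2-alkoxycarbonylallyl boronates to aldehydes and domino processes in which an aldehyde formed in situ is trapped by an internal allylboronate, but the two events have not been coupled in this way to close a cycloheptane. The seven-membered ring is closed in the second event by 7-exo-trig addition of the γ-carbon of the allylboronate to the aldehyde, the Claisen step itself closing no ring. C6 should be set by 1,3-chirality transfer: with the propyl group equatorial in the chair, the vinyl terminus is delivered to the alkene face on which the (S)-configured C–O bond lies, while the methyl group (trans to the carbinol carbon) stays equatorial. C3a and C4 should follow from the (E)-boronate geometry (C8a chain axial, aldehyde chain equatorial, hence O4 cis to C3) and from 1,3-allylic strain with the cis CH2B group, which holds H8a in the alkene plane so that the aldehyde adds on the C8 side and C3 ends trans to O8a. The step needs chemoselectivity (no reactive carbonyl exists before the rearrangement, and the tert-butyl ester keeps the O4 borate from lactonising), fidelity of the chair Claisen step (equatorial against axial propyl) and ring closure in preference to intermolecular allylboration, the last secured by high dilution.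

Step 15
Reactants: 21 γ-hydroxy ester
Product: 22 O4-TBDPS ether
Conditions: TBDPSCl, imidazole, DMAP (cat.), DMF, 45 °C
Reagents that add atoms: tert-butyldiphenylsilyl chloride, CC(C)(C)[Si](Cl)(c1ccccc1)c1ccccc1
Why: Silylation of the only free hydroxyl as an acid-resistant TBDPS ether keeps O4 from competing for the carboxyl group in the later lactonisation.

Step 16
Reactants: 22 O4-TBDPS ether
Product: 23 C7,C1' diol
Conditions: OsO4 (5 mol %), NMO, acetone–H2O, 23 °C
Reagents that add atoms: osmium tetroxide, O=[Os](=O)(=O)=O; N-methylmorpholine N-oxide, C[N+]1([O-])CCOCC1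
Why: Catalytic osmylation (Upjohn dihydroxylation) should select the electron-rich trisubstituted exocyclic alkene over the hindered electron-poor acrylate and add anti to the allylic C8–O bond (C8–H is held in the alkene plane by 1,3-allylic strain with the cis propyl group), which sets the C7 tertiary alcohol.

Step 17
Reactants: 23 diol
Product: 24 α-hydroxy ketone
Conditions: Dess–Martin periodinane, NaHCO3, CH2Cl2, 23 °C
Reagents that add atoms: none
Why: Dess–Martin oxidation converts the secondary C1' alcohol into the ketone, while the tertiary C7 alcohol cannot be oxidised.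

Step 18
Reactants: 24 α-hydroxy ketone
Product: 26 trans-fused α-methylene lactone diol, via seco acid 25 (not isolated)
Conditions: TFA–CH2Cl2–H2O (10:10:1), 0 → 23 °C
Reagents that add atoms: none
Why: Acidolysis removes the acetonide and the tert-butyl ester, and acid 25 should lactonise with O8a, the only free hydroxyl that can give a γ-lactone (O4 is silylated), so the trans ring fusion set in step 14 is carried into the lactone.

Step 19
Reactants: 26 lactone diol; 27 angelic acid
Product: 29 C8 angelate, via mixed anhydride 28 (not isolated)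
Conditions: 27, 2,4,6-trichlorobenzoyl chloride, Et3N, toluene, 23 °C; then 26, 80 °C
Reagents that add atoms: none
Why: Yamaguchi esterification through mixed anhydride 28 should acylate the secondary C8 hydroxyl (the tertiary C7 hydroxyl is inert) without Z to E isomerisation of the angelate.

Step 20
Reactants: 29 C8 angelate
Product: 30 (E)-enone silyl ether
Conditions: 2-iodoxybenzoic acid (IBX), 4-methoxypyridine N-oxide, DMSO, 23 °C
Reagents that add atoms: none
Why: IBX dehydrogenation of the ketone (only C2' is enolisable) should give the (E)-enone under neutral conditions that spare the angelate and the α-methylene lactone; doing this after O8 is acylated avoids oxa-Michael addition of a free C8 hydroxyl.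

Step 21
Reactants: 30 (E)-enone silyl ether
Product: 31 CNP0206014.2
Conditions: HF·pyridine, pyridine, THF, 0 → 23 °C
Reagents that add atoms: none
Why: Buffered fluoride desilylation unveils the C4 hydroxyl without affecting the esters, the enone or the α-methylene lactone.

Compound list
1 | (4R,5R)-2,2-dimethyl-1,3-dioxolane-4,5-dimethanol ((−)-2,3-O-isopropylidene-D-threitol) | OC[C@H]1OC(C)(C)O[C@@H]1CO | starting material
2 | [(4R,5R)-5-(tert-butyldimethylsilyloxymethyl)-2,2-dimethyl-1,3-dioxolan-4-yl]methanol | OC[C@H]1OC(C)(C)O[C@@H]1CO[Si](C)(C)C(C)(C)C | intermediate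
3 | (4S,5R)-5-(tert-butyldimethylsilyloxymethyl)-2,2-dimethyl-1,3-dioxolane-4-carbaldehyde (trans) | O=C[C@H]1OC(C)(C)O[C@@H]1CO[Si](C)(C)C(C)(C)C | intermediate
4 | trans-4-(2,2-dibromovinyl)-5-(TBS-oxymethyl)-2,2-dimethyl-1,3-dioxolane (ring centres as in 3) | BrC(Br)=C[C@H]1OC(C)(C)O[C@@H]1CO[Si](C)(C)C(C)(C)C | intermediate
5 | lithium acetylide: trans-4-(lithioethynyl)-5-(TBS-oxymethyl)-2,2-dimethyl-1,3-dioxolane | [Li]C#C[C@H]1OC(C)(C)O[C@@H]1CO[Si](C)(C)C(C)(C)C | intermediate
6 | trans-4-(prop-1-ynyl)-5-(TBS-oxymethyl)-2,2-dimethyl-1,3-dioxolane | CC#C[C@H]1OC(C)(C)O[C@@H]1CO[Si](C)(C)C(C)(C)C | intermediate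
7 | trans-4-[(E)-1-(tributylstannyl)prop-1-enyl]-5-(TBS-oxymethyl)-2,2-dimethyl-1,3-dioxolane (methyl cis to the dioxolane) | C/C=C(/[Sn](CCCC)(CCCC)CCCC)[C@H]1OC(C)(C)O[C@@H]1CO[Si](C)(C)C(C)(C)C | intermediate
8 | butanoyl chloride | CCCC(=O)Cl | starting material
9 | (E)-3-[trans-5-(TBS-oxymethyl)-2,2-dimethyl-1,3-dioxolan-4-yl]hept-2-en-4-one (methyl trans to the acyl group) | C/C=C(/C(=O)CCC)[C@H]1OC(C)(C)O[C@@H]1CO[Si](C)(C)C(C)(C)C | intermediate
10 | (2Z,4S)-3-[trans-5-(TBS-oxymethyl)-2,2-dimethyl-1,3-dioxolan-4-yl]hept-2-en-4-ol | CCC[C@H](O)/C(=C/C)[C@H]1OC(C)(C)O[C@@H]1CO[Si](C)(C)C(C)(C)C | intermediate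
11 | butyl vinyl ether | C=COCCCC | starting material
12 | O-vinyl ether of 10 (allyl vinyl ether, carbinol centre S) | CCC[C@H](OC=C)/C(=C/C)[C@H]1OC(C)(C)O[C@@H]1CO[Si](C)(C)C(C)(C)C | intermediate
13 | primary alcohol from 12 (TBS removed) | CCC[C@H](OC=C)/C(=C/C)[C@H]1OC(C)(C)O[C@@H]1CO | intermediate
14 | trans-dioxolane carbaldehyde carrying the allyl vinyl ether arm | CCC[C@H](OC=C)/C(=C/C)[C@H]1OC(C)(C)O[C@@H]1C=O | intermediate
15 | tert-butyl acrylate | C=CC(=O)OC(C)(C)C | starting material
16 | tert-butyl 2-[hydroxy(dioxolanyl)methyl]acrylate, Morita–Baylis–Hillman adduct of 14 (mixture at the new carbinol) | CCC[C@H](OC=C)/C(=C/C)[C@H]1OC(C)(C)O[C@@H]1C(O)C(=C)C(=O)OC(C)(C)C | intermediate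
17 | tert-butyl carbonate of 16 | CCC[C@H](OC=C)/C(=C/C)[C@H]1OC(C)(C)O[C@@H]1C(OC(=O)OC(C)(C)C)C(=C)C(=O)OC(C)(C)C | intermediate
18 | tert-butyl (E)-3-(dioxolanyl)-2-(pinacolatoborylmethyl)acrylate carrying the allyl vinyl ether arm (dioxolane cis to CH2B) | CCC[C@H](OC=C)/C(=C/C)[C@H]1OC(C)(C)O[C@@H]1/C=C(\CB2OC(C)(C)C(C)(C)O2)C(=O)OC(C)(C)C | intermediate
19 | Claisen aldehyde: C4 aldehyde, C6 methyl stereocentre set, (Z)-butylidene at C7, allylboronate intact | O=CC[C@H](C)/C(=C/CCC)[C@H]1OC(C)(C)O[C@@H]1/C=C(\CB2OC(C)(C)C(C)(C)O2)C(=O)OC(C)(C)C | intermediate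
20 | cyclised O4-pinacolborate of 21 | CC1(C)OB(O[C@H]2C[C@H](C)/C(=C/CCC)[C@H]3OC(C)(C)O[C@@H]3[C@H]2C(=C)C(=O)OC(C)(C)C)OC1(C)C | intermediate
21 | cycloheptane with C4 OH, C3a 1-(tert-butoxycarbonyl)vinyl, C8/C8a trans-acetonide, C7 (Z)-butylidene, C6 methyl (configurations as in the target) | O[C@H]1C[C@H](C)/C(=C/CCC)[C@H]2OC(C)(C)O[C@@H]2[C@H]1C(=C)C(=O)OC(C)(C)C | intermediate
22 | O4-tert-butyldiphenylsilyl ether of 21 | CC(C)(C)[Si](O[C@H]1C[C@H](C)/C(=C/CCC)[C@H]2OC(C)(C)O[C@@H]2[C@H]1C(=C)C(=O)OC(C)(C)C)(c1ccccc1)c1ccccc1 | intermediate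
23 | C7,C1' syn-diol from 22 (C7 OH trans to O8) | CC(C)(C)[Si](O[C@H]1C[C@H](C)[C@@](O)([C@H](O)CCC)[C@H]2OC(C)(C)O[C@@H]2[C@H]1C(=C)C(=O)OC(C)(C)C)(c1ccccc1)c1ccccc1 | intermediate
24 | C7 tertiary alcohol with butanoyl group (α-hydroxy ketone) | CC(C)(C)[Si](O[C@H]1C[C@H](C)[C@@](O)(C(=O)CCC)[C@H]2OC(C)(C)O[C@@H]2[C@H]1C(=C)C(=O)OC(C)(C)C)(c1ccccc1)c1ccccc1 | intermediate
25 | seco acid: 2-substituted acrylic acid with free C7, C8 and C8a hydroxyls | CC(C)(C)[Si](O[C@H]1C[C@H](C)[C@@](O)(C(=O)CCC)[C@@H](O)[C@H](O)[C@H]1C(=C)C(=O)O)(c1ccccc1)c1ccccc1 | intermediate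
26 | (3aR,4S,6S,7S,8S,8aR)-7-butanoyl-4-(TBDPS-oxy)-7,8-dihydroxy-6-methyl-3-methylidene-octahydrocyclohepta[b]furan-2-one | C=C1C(=O)O[C@@H]2[C@@H]1[C@@H](O[Si](c3ccccc3)(c3ccccc3)C(C)(C)C)C[C@H](C)[C@@](O)(C(=O)CCC)[C@H]2O | intermediate
27 | angelic acid, (Z)-2-methylbut-2-enoic acid | C/C=C(/C)C(=O)O | starting material
28 | angelic 2,4,6-trichlorobenzoic mixed anhydride | C/C=C(/C)C(=O)OC(=O)c1c(Cl)cc(Cl)cc1Cl | intermediate
29 | C8 angelate of 26 | C=C1C(=O)O[C@@H]2[C@@H]1[C@@H](O[Si](c3ccccc3)(c3ccccc3)C(C)(C)C)C[C@H](C)[C@@](O)(C(=O)CCC)[C@H]2OC(=O)/C(C)=C\C | intermediate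
30 | O4-TBDPS ether of the target, (E)-but-2-enoyl at C7 | C=C1C(=O)O[C@@H]2[C@@H]1[C@@H](O[Si](c3ccccc3)(c3ccccc3)C(C)(C)C)C[C@H](C)[C@@](O)(C(=O)/C=C/C)[C@H]2OC(=O)/C(C)=C\C | intermediate
31 | CNP0206014.2, (3aS,4S,6S,7S,8S,8aR)-7-[(E)-but-2-enoyl]-4,7-dihydroxy-6-methyl-3-methylidene-2-oxo-octahydrocyclohepta[b]furan-8-yl (Z)-2-methylbut-2-enoate | C=C1C(=O)O[C@@H]2[C@@H]1[C@@H](O)C[C@H](C)[C@@](O)(C(=O)/C=C/C)[C@H]2OC(=O)/C(C)=C\C | target

Total steps: 21. Longest linear sequence: 21 steps (1 → 31).

Steps most likely to fail

Step 14 (proposed new method). Three things may go wrong: loss of chirality transfer to C6 through the chair with an axial propyl group, slow seven-membered ring closure that lets the aldehyde oligomerise, or lactonisation of the O4 borate. The fallback separates the two events and uses known chemistry; it sets out from 17 and returns at 21. Carbonate 17 is heated alone in toluene at 110 °C, so that only the Claisen rearrangement occurs, and the aldehyde carbonate F1 is isolated. F1 is then cyclised by Pd(PPh3)4-catalysed umpolung allylation with InI in THF at 23 °C (the allylic carbonate becomes an allylmetal, which adds through its γ-carbon to the aldehyde in a cyclic transition state). Aqueous work-up should give 21.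

Step 16. The risks are poor facial selectivity at the exocyclic alkene and competing osmylation of the acrylate. The fallback sets out from 22 and returns at 23, and changes the element of control. Woodward cis-hydroxylation (I2, AgOAc, wet AcOH, 23 °C) starts with electrophilic iodination, which ignores the acrylate, and places the cis-diol on the face opposite to the first attack. It should give the hydroxy acetate F2, and methanolysis (K2CO3, MeOH, 0 °C) then gives 23.

Step 20. The risks are sluggish enolisation of the hindered ketone under IBX and oxidative side reactions. The fallback sets out from 29 and returns at 30. Acid-mediated α-selenenylation (PhSeCl, EtOAc, 23 °C) should give the α-phenylselanyl ketone F3. Oxidation with H2O2 and pyridine in CH2Cl2 at 0 °C gives the selenoxide F4, which undergoes syn-elimination at 23 °C to the (E)-enone 30.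

Further compounds
F1 | step 14 | Claisen aldehyde of carbonate 17 (C4 aldehyde, allylic tert-butyl carbonate intact) | O=CC[C@H](C)/C(=C/CCC)[C@H]1OC(C)(C)O[C@@H]1C(OC(=O)OC(C)(C)C)C(=C)C(=O)OC(C)(C)C
F2 | step 16 | C1' acetate of diol 23 (C7 OH free) | CC(C)(C)[Si](O[C@H]1C[C@H](C)[C@@](O)([C@H](OC(C)=O)CCC)[C@H]2OC(C)(C)O[C@@H]2[C@H]1C(=C)C(=O)OC(C)(C)C)(c1ccccc1)c1ccccc1
F3 | step 20 | 2'-phenylselanyl derivative of ketone 29 (both C2' epimers) | C=C1C(=O)O[C@@H]2[C@@H]1[C@@H](O[Si](c3ccccc3)(c3ccccc3)C(C)(C)C)C[C@H](C)[C@@](O)(C(=O)C([Se]c3ccccc3)CC)[C@H]2OC(=O)/C(C)=C\C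
F4 | step 20 | selenoxide of F3 | C=C1C(=O)O[C@@H]2[C@@H]1[C@@H](O[Si](c3ccccc3)(c3ccccc3)C(C)(C)C)C[C@H](C)[C@@](O)(C(=O)C([Se](=O)c3ccccc3)CC)[C@H]2OC(=O)/C(C)=C\C
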